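## The problem

Target 32 is an ent-labdane: a trans-fused decalin (rings A and B) with an exocyclic C8=C17 alkene, a five-carbon chain on C9, and acetoxymethyl groups on C4 (C19) and on C13 (C16). The bicycle has four stereocentres. C4 and C10 are quaternary and 1,3-related, with C19 and the C10 methyl (C20) on the same face. C5 and C9 each adjoin C10, so once C10 exists a hydrogen can be delivered to both from the face opposite C20. C4 cannot be corrected later, so it has to be set absolutely and then made to steer C10. In the chain, the 13Z alkene holds the C16 oxygen cis to the C15 carboxyl, so a free 16-hydroxyl would close onto C15 as the butenolide. The two oxygens therefore need separate handling, and the acid should appear last by a step that hydrolyses nothing. The 8(17)-alkene moves into the ring under acid, the acetates do not survive hydride or amide base, and C9 can epimerise whenever C11 is a carbonyl. The feature that invites a cycloaddition is ring B: C8 (bearing C17) and C9 (bearing C11) lie between C7 and C10, which is the imprint of a but-2-ynoate added across a C10=C5–C6=C7 diene anchored on ring A.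

## Retrosynthesis

**End game (32 ← 31 ← 30 ← 29 ← 28).** No skeletal bond is cut. The acid 32 is taken back to enal 31 and allylic alcohol 30, so the last step is a chlorite oxidation that leaves both acetates alone. The acetates of 30 come from diol 28 through silyl ether 29. C15 stays silylated while C16 and C19 are acylated, so a 16-hydroxyl never faces a C15 carbonyl and the butenolide cannot form.

**C12–C13 (28 ← 22 + 26).** The chain is cut between the sp3 carbon C12 and the sp2 carbon C13. A cut at C11–C12 would need a substitution at a β-branched homoallylic carbon that eliminates easily into conjugation. An olefination at C13=C14 gives no reliable control of the 13Z geometry. The chosen cut gives bicyclic diene alcohol 22 and four-carbon vinyl iodide 26, in which the alkene geometry is already fixed. The forward step must hydroborate the monosubstituted alkene of 22 in the presence of the 8(17)-alkene and couple with retention.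

**Vinyl iodide (26 ← 25 ← 24 ← 23).** The geometry comes from syn addition of tin hydride to symmetrical but-2-yne-1,4-diol 23, so no regiochemical question arises in forming stannane 24. The tributyltin group then serves twice. It shields the neighbouring hydroxyl so that only the remote one is silylated (25), and it is exchanged for iodine with retention (26).

**C11=C12 (22 ← 21 ← 20 ← 19 ← 18).** The vinyl group of 21 is cut at the alkene to aldehyde 20, which comes from alcohol 19 and ester 18. This uses the C11 ester delivered by the cycloaddition and adds only one carbon. The silyl group is removed at diene 21 to give 22, because the acetate that replaces it could not survive the earlier steps.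

**Adjusting ring B (18 ← 16 ← 15).** No skeletal bond is cut. The β,γ-unsaturated ester 18 is traced to the conjugated ester 16, from which kinetic deprotonation at C17 and protonation at C9 make the exocyclic alkene and the C9 stereocentre together. Ester 16 comes from diene ester 15 by saturating the 5,6-alkene, which sets C5.

**Key cut, C9–C10 and C7–C8 (15 ← 13 + 14).** Removing C8, C9, C11 and C17 as methyl but-2-ynoate 14 leaves the monocyclic diene 13 with one stereocentre. Neighbouring two-bond cuts of ring B (C5–C10 with C8–C9, or an annulation through C5–C6) would need an open-chain or more oxidised precursor and would not deliver C11 and C17 at usable oxidation levels. The forward reaction must be regioselective (ester carbon to C10) and must take the dienophile to the diene face away from the C4 silyloxymethyl group.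

**Ring A diene (13 ← 12 ← 11 ← 10 ← 8 ← 6 ← 3 ← 1 + 2).** The vinyl group of 13 is cut at C5–C6 to enol triflate 10, which avoids a cationic dehydration. Triflate 10 comes from keto ester 8, since that ketone can enolise only toward C10. The two methyl groups come from enolate alkylations of keto ester 1. The first, made through the valine-derived enamine 3 from auxiliary 2, sets C4 in keto ester 6. Alcohol 12 and ester 11 carry C19 from the ester level to the silyl ether.

## Roads not taken

Alternative 1: This plan cuts C4–C18 and C3–C18 and builds the C4 quaternary centre last on a finished trans-decalin. A hydroxyl-directed Simmons–Smith methylenation across C3–C4 gives cyclopropane A1, and later hydrogenolysis of the C3–C18 bond turns the bridging carbon into the C18 methyl. Its merit is stereocontrol: the zinc alkoxide and the rigid decalin fix the face, so the C4/C10 relationship is secure. On that point it is better than the chosen plan, which relies on a flexible diene. Its weakness is scope. A1 has a bare ring B with only a masked C9 ketone, so C8, C17, the whole chain and the exocyclic alkene remain to be built next to the quaternary C10. The cyclopropane must also be opened regioselectively under acidic hydrogenation before any acid-labile alkene is present. Against its firmer stereocontrol the chosen plan sets a much shorter path to a ring B that already carries C11 and C17, and a stage (15) at which a minor C10 epimer can still be removed cheaply.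

Alternative 2: This plan cuts C5–C10 and C8–C9 and closes both rings in one Lewis acid-catalysed intramolecular Diels–Alder reaction, giving octalin aldehyde A2 with C5, C9 and C10 set. It has the largest gain in complexity per step, and because the open-chain substrate is achiral it could in principle be made enantioselective with a chiral catalyst and no auxiliary. In ring-forming power it is superior to the chosen plan. Its weak points lie after the key step. The C4 gem-diester of A2 must be split into a methyl and an acetoxymethyl group by steric differentiation and a full deoxygenation. The C8 silyloxymethyl group is a sacrificial centre that must be turned into the exocyclic methylene. The 6,7-alkene must be saturated selectively. The dienophile that creates quaternary C10 is a β,β-disubstituted enal, a poor partner for asymmetric catalysis. The chosen plan forms only one stereocentre in its key step, but C4 arrives already differentiated and C11 and C17 need only a deconjugation, so fewer corrective steps follow.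

Alternative 3: This plan cuts C9–C10 and builds ring B by one-carbon expansion of a five-membered ring. Methylation at selenium triggers a semipinacol shift of C10 from C8 to C9, giving ketone A3 with the protected chain on C9 and the C8 carbonyl in place. Its merits are real. The chain arrives in one piece, C9 can be corrected by equilibration, and the 8-ketone gives the exocyclic alkene by simple methylenation, without the regiochemical question of the chosen deconjugation. Its weak points are access and finish. A trans-fused five-membered ring B carrying C4, C5 and C10 is harder to make than the decalin itself. The migrating group is decided by alignment in a strained system. Stoichiometric selenium and AgBF4 are needed. The chain of A3 still lacks C14 and C15, and olefination of a C13 ketone does not control the 13Z geometry. The chosen plan reaches the bicycle in one cycloaddition from a monocyclic diene and fixes the alkene geometry in the coupling partner. It has to accept a less certain C9/C8 adjustment.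

Key step: step 8

Assumption: methylation of the lithioenamine from 3 under the toluene/HMPA protocol is taken to give the 1R ketimine 5. If the sense is opposite, the THF protocol or the D-valine ester gives the same keto ester 6.

Naming remark: bicyclic compounds are named on the ent-labdane skeleton with labdane numbering (C18 = methyl on C4, C19 = CH2O on C4, C20 = methyl on C10, C17 on C8, C11 on C9). CIP descriptors refer to that numbering.

## Route

Step 1
Reactants: 1 methyl 2-oxocyclohexane-1-carboxylate; 2 tert-butyl L-valinate
Product: 3 methyl 2-{[(2S)-1-tert-butoxy-3-methyl-1-oxobutan-2-yl]amino}cyclohex-1-ene-1-carboxylate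
Conditions: BF3·OEt2 (cat.), benzene, reflux, Dean–Stark
Reagents that add atoms: none
Why: Condensation of a β-keto ester with a primary amine gives the hydrogen-bonded enamino ester on azeotropic removal of water; the valine stereocentre is not touched.

Step 2
Reactants: 3 methyl 2-{[(2S)-1-tert-butoxy-3-methyl-1-oxobutan-2-yl]amino}cyclohex-1-ene-1-carboxylate
Product: 6 methyl (1R)-1-methyl-2-oxocyclohexane-1-carboxylate, via lithioenamine 4 (not isolated), via methylated ketimine 5 (not isolated)
Conditions: LiN(iPr)2, toluene, −78 °C; HMPA, MeI, −78 → −55 °C; then 1 M aq HCl, rt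
Reagents that add atoms: iodomethane, CI
Why: Auxiliary-controlled alkylation of a chelated chiral lithioenamine: lithium is held by the valine ester carbonyl and the isopropyl group screens one face, so methyl iodide should add to the other and set the quaternary carbon (later C4) as R; mild acid hydrolysis of the ketimine releases the keto ester and the auxiliary.

Step 3
Reactants: 6 methyl (1R)-1-methyl-2-oxocyclohexane-1-carboxylate
Product: 8 methyl (1R)-1,3-dimethyl-2-oxocyclohexane-1-carboxylate, via lithium enolate 7 (not isolated)
Conditions: LiN(iPr)2, THF, −78 °C; MeI, −78 → 0 °C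
Reagents that add atoms: iodomethane, CI
Why: Kinetic enolate alkylation; C1 is quaternary, so the ketone can enolise only toward C3, and the configuration of the new C3 centre is irrelevant because it becomes sp2 in the next step.

Step 4
Reactants: 8 methyl (1R)-1,3-dimethyl-2-oxocyclohexane-1-carboxylate
Product: 10 methyl (1R)-1,3-dimethyl-2-{[(trifluoromethyl)sulfonyl]oxy}cyclohex-2-ene-1-carboxylate, via potassium enolate 9 (not isolated)
Conditions: KN(SiMe3)2, THF, −78 → −20 °C; PhNTf2, −78 °C → rt
Reagents that add atoms: N-phenylbis(trifluoromethanesulfonimide), O=S(=O)(N(c1ccccc1)S(=O)(=O)C(F)(F)F)C(F)(F)F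
Why: Enol triflate formation from the only possible enolate; O-sulfonylation of hindered tetrasubstituted cyclohexanone enolates with PhNTf2 is standard for 2,2,6-trisubstituted cyclohexanones.

Step 5
Reactants: 10 methyl (1R)-1,3-dimethyl-2-{[(trifluoromethyl)sulfonyl]oxy}cyclohex-2-ene-1-carboxylate
Product: 11 methyl (1R)-2-ethenyl-1,3-dimethylcyclohex-2-ene-1-carboxylate
Conditions: tributyl(vinyl)stannane, Pd(PPh3)4 (5 mol%), LiCl, THF, reflux
Reagents that add atoms: tributyl(vinyl)stannane, C=C[Sn](CCCC)(CCCC)CCCC
Why: Stille coupling of a cyclohexenyl triflate with a vinylstannane in the presence of LiCl, known for 2,6,6-trisubstituted cyclohexenyl triflates; the diene forms without any cationic intermediate and the quaternary centre is untouched.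

Step 6
Reactants: 11 methyl (1R)-2-ethenyl-1,3-dimethylcyclohex-2-ene-1-carboxylate
Product: 12 [(1R)-2-ethenyl-1,3-dimethylcyclohex-2-en-1-yl]methanol
Conditions: LiAlH4, Et2O, 0 °C
Reagents that add atoms: none
Why: Hydride reduction of a hindered ester to the neopentyl alcohol; the unactivated diene is inert to LiAlH4.

Step 7
Reactants: 12 [(1R)-2-ethenyl-1,3-dimethylcyclohex-2-en-1-yl]methanol
Product: 13 tert-butyl{[(1R)-2-ethenyl-1,3-dimethylcyclohex-2-en-1-yl]methoxy}diphenylsilane
Conditions: TBDPSCl, imidazole, DMAP (cat.), DMF, rt
Reagents that add atoms: tert-butyl(chloro)diphenylsilane, CC(C)(C)[Si](Cl)(c1ccccc1)c1ccccc1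
Why: Silylation of a primary alcohol; the bulky silyl ether survives all steps up to step 14 and serves as the face-differentiating group in the cycloaddition.

Step 8
Reactants: 13 tert-butyl{[(1R)-2-ethenyl-1,3-dimethylcyclohex-2-en-1-yl]methoxy}diphenylsilane; 14 methyl but-2-ynoate
Product: 15 methyl (4R,10R)-19-(tert-butyldiphenylsilyloxy)-12,13,14,15,16-pentanor-ent-labda-5,8-dien-11-oate
Conditions: 14 (6 equiv, neat), BHT (cat.), sealed tube, 130–140 °C
Reagents that add atoms: none
Why: A concerted but asynchronous thermal [4+2] cycloaddition of normal electron demand between the s-cis diene C10=C5–C6=C7 and the ynoate; the closest known reaction type is the Diels–Alder reaction of 2,6,6-trisubstituted 1-vinylcyclohexenes with acetylenic esters. Ring B is closed as a six-membered carbocycle by the cycloaddition itself, both new σ bonds (C7–C8 and C9–C10) forming on the same face of the diene to leave a 1,4-cyclohexadiene, and an alkyne dienophile raises no endo/exo question. Regiochemistry should follow the diene HOMO: the largest coefficient is at the unsubstituted terminus C7, which pairs with the β-carbon of the ynoate (C8), and the charge that develops in the asynchronous transition state is best carried by the fully substituted C10, so the ester-bearing carbon C9 bonds to C10. The one new stereocentre, C10, is controlled by C4: in the reactive conformer the pseudoequatorial position on C4 lies near the diene plane and eclipses the inner vinyl C–H (1,2-allylic strain), so the larger silyloxymethyl group should sit pseudoaxial and cover one face over C5 and C10. The ynoate should then add to the opposite face, which pushes the C10 methyl toward the side of C19 and gives the 4R,10R product. The step needs facial and regiochemical selectivity; the first rests on the size of the silyl ether, the second on the unsymmetrical substitution of the diene. Any minor C10 epimer or regioisomer is to be removed by chromatography at this stage.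

Step 9
Reactants: 15 methyl (4R,10R)-19-(tert-butyldiphenylsilyloxy)-12,13,14,15,16-pentanor-ent-labda-5,8-dien-11-oate
Product: 16 methyl (4R,5S,10R)-19-(tert-butyldiphenylsilyloxy)-12,13,14,15,16-pentanor-ent-labd-8-en-11-oate
Conditions: H2 (4 atm), Pd/C, EtOAc, rt
Reagents that add atoms: none
Why: Heterogeneous hydrogenation reduces the trisubstituted 5,6-alkene while the tetrasubstituted conjugated 8,9-alkene resists; hydrogen should add from the face opposite the axial C20 and C19 groups, giving the trans ring fusion (5S).

Step 10
Reactants: 16 methyl (4R,5S,10R)-19-(tert-butyldiphenylsilyloxy)-12,13,14,15,16-pentanor-ent-labd-8-en-11-oate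
Product: 18 methyl (4R,5S,9R,10R)-19-(tert-butyldiphenylsilyloxy)-12,13,14,15,16-pentanor-ent-labd-8(17)-en-11-oate, via lithium dienolate 17 (not isolated)
Conditions: LiN(iPr)2, THF/HMPA, −78 °C; then AcOH, −78 °C
Reagents that add atoms: none
Why: Deconjugative protonation of an α,β-unsaturated ester, as in the conversion of β-cyclogeranate-type esters into their γ isomers: the amide removes a hydrogen from the C17 methyl, which is cis to the ester, and the dienolate is protonated kinetically at the α-carbon C9. The proton should enter anti to the axial C20 methyl, leaving C11 equatorial (9R).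

Step 11
Reactants: 18 methyl (4R,5S,9R,10R)-19-(tert-butyldiphenylsilyloxy)-12,13,14,15,16-pentanor-ent-labd-8(17)-en-11-oate
Product: 19 (4R,5S,9R,10R)-19-(tert-butyldiphenylsilyloxy)-12,13,14,15,16-pentanor-ent-labd-8(17)-en-11-ol
Conditions: LiAlH4, THF, 0 °C
Reagents that add atoms: none
Why: Hydride reduction of the ester to the primary alcohol; addition to the carbonyl is faster than enolisation, so C9 and the exocyclic alkene are retained, and the silyl ether tolerates LiAlH4 at 0 °C.

Step 12
Reactants: 19 (4R,5S,9R,10R)-19-(tert-butyldiphenylsilyloxy)-12,13,14,15,16-pentanor-ent-labd-8(17)-en-11-ol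
Product: 20 (4R,5S,9R,10R)-19-(tert-butyldiphenylsilyloxy)-12,13,14,15,16-pentanor-ent-labd-8(17)-en-11-al
Conditions: Dess–Martin periodinane, NaHCO3, CH2Cl2, 0 °C → rt
Reagents that add atoms: none
Why: Dess–Martin oxidation under buffered, near-neutral conditions, chosen so that the β,γ-unsaturated aldehyde neither epimerises at C9 nor conjugates; the aldehyde is used without storage.

Step 13
Reactants: 20 (4R,5S,9R,10R)-19-(tert-butyldiphenylsilyloxy)-12,13,14,15,16-pentanor-ent-labd-8(17)-en-11-al
Product: 21 (4R,5S,9R,10R)-19-(tert-butyldiphenylsilyloxy)-13,14,15,16-tetranor-ent-labda-8(17),11-diene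
Conditions: Ph3PCH3Br, KN(SiMe3)2, THF, 0 °C; then 20, −78 → 0 °C
Reagents that add atoms: methyltriphenylphosphonium bromide, C[P+](c1ccccc1)(c1ccccc1)c1ccccc1.[Br-]
Why: Wittig methylenation; addition of the unstabilised ylide to the aldehyde at low temperature should be faster than α-deprotonation, so C9 keeps its configuration.

Step 14
Reactants: 21 (4R,5S,9R,10R)-19-(tert-butyldiphenylsilyloxy)-13,14,15,16-tetranor-ent-labda-8(17),11-diene
Product: 22 (4R,5S,9R,10R)-13,14,15,16-tetranor-ent-labda-8(17),11-dien-19-ol
Conditions: TBAF, THF, 50 °C
Reagents that add atoms: none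
Why: Fluoride cleavage of the silyl ether; the hydrocarbon diene is inert, and removal here lets C19 be acetylated together with C16 in step 19.

Step 15
Reactants: 23 but-2-yne-1,4-diol
Product: 24 (2E)-2-(tributylstannyl)but-2-ene-1,4-diol
Conditions: Bu3SnH, PdCl2(PPh3)2 (2 mol%), THF, rt
Reagents that add atoms: tributyltin hydride, CCCC[SnH](CCCC)CCCC
Why: Palladium-catalysed hydrostannation adds tin and hydrogen syn across the alkyne, so the two hydroxymethyl groups end cis; the alkyne is symmetrical and no regiochemical question arises.

Step 16
Reactants: 24 (2E)-2-(tributylstannyl)but-2-ene-1,4-diol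
Product: 25 (2E)-4-[(tert-butyldimethylsilyl)oxy]-2-(tributylstannyl)but-2-en-1-ol
Conditions: TBSCl (1.05 equiv), imidazole, CH2Cl2, −20 °C
Reagents that add atoms: tert-butyl(chloro)dimethylsilane, CC(C)(C)[Si](C)(C)Cl
Why: Selective monosilylation of a diol: the C1 hydroxyl is flanked by the carbon bearing the bulky tributyltin group, so the remote C4 hydroxyl (the future C15 oxygen) should react first.

Step 17
Reactants: 25 (2E)-4-[(tert-butyldimethylsilyl)oxy]-2-(tributylstannyl)but-2-en-1-ol
Product: 26 (2E)-4-[(tert-butyldimethylsilyl)oxy]-2-iodobut-2-en-1-ol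
Conditions: I2, CH2Cl2, 0 °C
Reagents that add atoms: iodine, [I][I]
Why: Iododestannylation of a vinylstannane proceeds with retention, so the iodine stays cis to the vinylic hydrogen and the two oxygenated carbons stay cis to each other.

Step 18
Reactants: 22 (4R,5S,9R,10R)-13,14,15,16-tetranor-ent-labda-8(17),11-dien-19-ol; 26 (2E)-4-[(tert-butyldimethylsilyl)oxy]-2-iodobut-2-en-1-ol
Product: 28 (4R,5S,9R,10S,13Z)-15-[(tert-butyldimethylsilyl)oxy]-ent-labda-8(17),13-diene-16,19-diol, via alkylborane 27 (not isolated)
Conditions: 9-BBN (2.5 equiv), THF, rt; then 26, PdCl2(dppf) (5 mol%), AsPh3, Cs2CO3, DMF/H2O, rt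
Reagents that add atoms: none
Why: B-alkyl Suzuki–Miyaura coupling: 9-BBN hydroborates the monosubstituted C11=C12 alkene far faster than the hindered 1,1-disubstituted 8(17)-alkene and places boron on C12, with the extra equivalent taken up by the C19 hydroxyl as a borinate that hydrolyses on work-up. Coupling with the vinyl iodide goes with retention and forms C12–C13 with the 13Z geometry already in place.

Step 19
Reactants: 28 (4R,5S,9R,10S,13Z)-15-[(tert-butyldimethylsilyl)oxy]-ent-labda-8(17),13-diene-16,19-diol
Product: 29 (4R,5S,9R,10S,13Z)-15-[(tert-butyldimethylsilyl)oxy]-ent-labda-8(17),13-diene-16,19-diyl diacetate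
Conditions: Ac2O, pyridine, DMAP (cat.), CH2Cl2, rt
Reagents that add atoms: acetic anhydride, CC(=O)OC(C)=O
Why: Acylation of both primary hydroxyls; DMAP catalysis is needed for the axial neopentyl C19 hydroxyl, and C15 is still silylated so only C16 and C19 receive acetate.

Step 20
Reactants: 29 (4R,5S,9R,10S,13Z)-15-[(tert-butyldimethylsilyl)oxy]-ent-labda-8(17),13-diene-16,19-diyl diacetate
Product: 30 (4R,5S,9R,10S,13Z)-15-hydroxy-ent-labda-8(17),13-diene-16,19-diyl diacetate
Conditions: HF·pyridine, pyridine/THF, 0 °C
Reagents that add atoms: none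
Why: Buffered fluoride cleavage of a primary allylic silyl ether; the medium is neither basic enough for acetyl migration from O16 to O15 nor acidic enough to move the exocyclic alkene.

Step 21
Reactants: 30 (4R,5S,9R,10S,13Z)-15-hydroxy-ent-labda-8(17),13-diene-16,19-diyl diacetate
Product: 31 (4R,5S,9R,10S,13Z)-16,19-diacetoxy-ent-labda-8(17),13-dien-15-al
Conditions: MnO2, CH2Cl2, rt
Reagents that add atoms: none
Why: Manganese dioxide oxidation of an allylic alcohol to the enal under neutral conditions, which should preserve the alkene geometry; no free hydroxyl is present to form a lactol.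

Step 22
Reactants: 31 (4R,5S,9R,10S,13Z)-16,19-diacetoxy-ent-labda-8(17),13-dien-15-al
Product: 32 (4R,5S,9R,10S,13Z)-16,19-diacetoxy-ent-labda-8(17),13-dien-15-oic acid
Conditions: NaClO2, NaH2PO4, 2-methylbut-2-ene, t-BuOH/H2O, 0 °C → rt
Reagents that add atoms: sodium chlorite, [Na+].[O-]Cl=O
Why: Pinnick oxidation converts the enal into the acid without touching the acetates; the alkene scavenger removes hypochlorous acid before it can add to the exocyclic or the trisubstituted alkene.

## Compound list

1 | methyl 2-oxocyclohexane-1-carboxylate | COC(=O)C1CCCCC1=O | starting material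
2 | tert-butyl L-valinate | CC(C)[C@H](N)C(=O)OC(C)(C)C | starting material
3 | methyl 2-{[(2S)-1-tert-butoxy-3-methyl-1-oxobutan-2-yl]amino}cyclohex-1-ene-1-carboxylate | COC(=O)C1=C(N[C@@H](C(C)C)C(=O)OC(C)(C)C)CCCC1 | intermediate
4 | N-lithio derivative of 3 (lithioenamine) | COC(=O)C1=C(N([Li])[C@@H](C(C)C)C(=O)OC(C)(C)C)CCCC1 | intermediate
5 | methyl (1R)-2-{[(2S)-1-tert-butoxy-3-methyl-1-oxobutan-2-yl]imino}-1-methylcyclohexane-1-carboxylate | COC(=O)[C@]1(C)CCCCC1=N[C@@H](C(C)C)C(=O)OC(C)(C)C | intermediate
6 | methyl (1R)-1-methyl-2-oxocyclohexane-1-carboxylate | COC(=O)[C@]1(C)CCCCC1=O | intermediate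
7 | lithium enolate of 6, enolised toward C3 | COC(=O)[C@]1(C)CCCC=C1O[Li] | intermediate
8 | methyl (1R)-1,3-dimethyl-2-oxocyclohexane-1-carboxylate (both C3 epimers) | COC(=O)[C@]1(C)CCCC(C)C1=O | intermediate
9 | potassium enolate of 8 (C2=C3) | COC(=O)[C@]1(C)CCCC(C)=C1O[K] | intermediate
10 | methyl (1R)-1,3-dimethyl-2-{[(trifluoromethyl)sulfonyl]oxy}cyclohex-2-ene-1-carboxylate | COC(=O)[C@]1(C)CCCC(C)=C1OS(=O)(=O)C(F)(F)F | intermediate
11 | methyl (1R)-2-ethenyl-1,3-dimethylcyclohex-2-ene-1-carboxylate | COC(=O)[C@]1(C)CCCC(C)=C1C=C | intermediate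
12 | [(1R)-2-ethenyl-1,3-dimethylcyclohex-2-en-1-yl]methanol | OC[C@]1(C)CCCC(C)=C1C=C | intermediate
13 | tert-butyl{[(1R)-2-ethenyl-1,3-dimethylcyclohex-2-en-1-yl]methoxy}diphenylsilane | C=CC1=C(C)CCC[C@@]1(C)CO[Si](c1ccccc1)(c1ccccc1)C(C)(C)C | intermediate
14 | methyl but-2-ynoate | CC#CC(=O)OC | starting material
15 | methyl (4R,10R)-19-(tert-butyldiphenylsilyloxy)-12,13,14,15,16-pentanor-ent-labda-5,8-dien-11-oate (C20 cis to C19) | CC1=C(C(=O)OC)[C@]2(C)CCC[C@@](C)(CO[Si](c3ccccc3)(c3ccccc3)C(C)(C)C)C2=CC1 | intermediate
16 | methyl (4R,5S,10R)-19-(tert-butyldiphenylsilyloxy)-12,13,14,15,16-pentanor-ent-labd-8-en-11-oate (trans-fused) | CC1=C(C(=O)OC)[C@]2(C)CCC[C@@](C)(CO[Si](c3ccccc3)(c3ccccc3)C(C)(C)C)[C@H]2CC1 | intermediate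
17 | lithium dienolate of 16 (C17=C8, C9=C11) | C=C1CC[C@@H]2[C@](C)(CO[Si](c3ccccc3)(c3ccccc3)C(C)(C)C)CCC[C@@]2(C)C1=C(OC)O[Li] | intermediate
18 | methyl (4R,5S,9R,10R)-19-(tert-butyldiphenylsilyloxy)-12,13,14,15,16-pentanor-ent-labd-8(17)-en-11-oate | C=C1CC[C@@H]2[C@](C)(CO[Si](c3ccccc3)(c3ccccc3)C(C)(C)C)CCC[C@@]2(C)[C@@H]1C(=O)OC | intermediate
19 | (4R,5S,9R,10R)-19-(tert-butyldiphenylsilyloxy)-12,13,14,15,16-pentanor-ent-labd-8(17)-en-11-ol | C=C1CC[C@@H]2[C@](C)(CO[Si](c3ccccc3)(c3ccccc3)C(C)(C)C)CCC[C@@]2(C)[C@@H]1CO | intermediate
20 | (4R,5S,9R,10R)-19-(tert-butyldiphenylsilyloxy)-12,13,14,15,16-pentanor-ent-labd-8(17)-en-11-al | C=C1CC[C@@H]2[C@](C)(CO[Si](c3ccccc3)(c3ccccc3)C(C)(C)C)CCC[C@@]2(C)[C@@H]1C=O | intermediate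
21 | (4R,5S,9R,10R)-19-(tert-butyldiphenylsilyloxy)-13,14,15,16-tetranor-ent-labda-8(17),11-diene | C=C1CC[C@@H]2[C@](C)(CO[Si](c3ccccc3)(c3ccccc3)C(C)(C)C)CCC[C@@]2(C)[C@@H]1C=C | intermediate
22 | (4R,5S,9R,10R)-13,14,15,16-tetranor-ent-labda-8(17),11-dien-19-ol | C=C1CC[C@@H]2[C@](C)(CO)CCC[C@@]2(C)[C@@H]1C=C | intermediate
23 | but-2-yne-1,4-diol | OCC#CCO | starting material
24 | (2E)-2-(tributylstannyl)but-2-ene-1,4-diol | OC/C=C(\CO)[Sn](CCCC)(CCCC)CCCC | intermediate
25 | (2E)-4-[(tert-butyldimethylsilyl)oxy]-2-(tributylstannyl)but-2-en-1-ol | CC(C)(C)[Si](C)(C)OC/C=C(\CO)[Sn](CCCC)(CCCC)CCCC | intermediate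
26 | (2E)-4-[(tert-butyldimethylsilyl)oxy]-2-iodobut-2-en-1-ol | CC(C)(C)[Si](C)(C)OC/C=C(\CO)I | intermediate
27 | (4R,5S,9R,10S)-12-(9-borabicyclo[3.3.1]nonan-9-yl)-13,14,15,16-tetranor-ent-labd-8(17)-en-19-yl 9-borabicyclo[3.3.1]nonan-9-yl ether (alkylborane) | C=C1CC[C@@H]2[C@](C)(COB3C4CCCC3CCC4)CCC[C@@]2(C)[C@@H]1CCB1C2CCCC1CCC2 | intermediate
28 | (4R,5S,9R,10S,13Z)-15-[(tert-butyldimethylsilyl)oxy]-ent-labda-8(17),13-diene-16,19-diol | C=C1CC[C@@H]2[C@](C)(CO)CCC[C@@]2(C)[C@@H]1CC/C(=C/CO[Si](C)(C)C(C)(C)C)CO | intermediate
29 | (4R,5S,9R,10S,13Z)-15-[(tert-butyldimethylsilyl)oxy]-ent-labda-8(17),13-diene-16,19-diyl diacetate | C=C1CC[C@@H]2[C@](C)(COC(C)=O)CCC[C@@]2(C)[C@@H]1CC/C(=C/CO[Si](C)(C)C(C)(C)C)COC(C)=O | intermediate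
30 | (4R,5S,9R,10S,13Z)-15-hydroxy-ent-labda-8(17),13-diene-16,19-diyl diacetate | C=C1CC[C@@H]2[C@](C)(COC(C)=O)CCC[C@@]2(C)[C@@H]1CC/C(=C/CO)COC(C)=O | intermediate
31 | (4R,5S,9R,10S,13Z)-16,19-diacetoxy-ent-labda-8(17),13-dien-15-al | C=C1CC[C@@H]2[C@](C)(COC(C)=O)CCC[C@@]2(C)[C@@H]1CC/C(=C/C=O)COC(C)=O | intermediate
32 | (4R,5S,9R,10S,13Z)-16,19-diacetoxy-ent-labda-8(17),13-dien-15-oic acid | C=C1CC[C@@H]2[C@](C)(COC(C)=O)CCC[C@@]2(C)[C@@H]1CC/C(=C/C(=O)O)COC(C)=O | target

## Step count and least certain steps

Total step count: 22. Longest linear sequence: 19 steps (steps 1–14 and 18–22). The three-step preparation of vinyl iodide 26 (steps 15–17) is a side branch that joins at step 18.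

**Step 8 (key step).** The ynoate is a sluggish dienophile and the diene has to reach a strained s-cis geometry. At the temperature needed, the diene may isomerise by [1,5]-hydrogen shift before it adds. The heat may also erode the facial preference at C10, because the two groups on C4 differ only beyond their first carbon. Partial loss of regiocontrol is also possible. Fallback, from 13 back to 15: Lewis acid-promoted cycloaddition of 13 with but-2-ynal (Me2AlCl, CH2Cl2, −78 °C) should give (4R,10R)-19-(tert-butyldiphenylsilyloxy)-12,13,14,15,16-pentanor-ent-labda-5,8-dien-11-al F1 at a temperature where the diene is stable and the facial bias is better expressed. Chlorite oxidation (NaClO2, NaH2PO4, 2-methylbut-2-ene) then gives (4R,10R)-19-(tert-butyldiphenylsilyloxy)-12,13,14,15,16-pentanor-ent-labda-5,8-dien-11-oic acid F2, and methylation of the carboxylate (MeI, K2CO3, DMF) returns to 15.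

**Step 10.** Deprotonation may occur at the ring carbon C7 instead of the C17 methyl, giving the endocyclic 7-ene. The dienolate may be protonated at C17, which returns 16. The proton may also enter C9 from the wrong face. Fallback, from 16 back to 18: photochemical deconjugation (254 nm, hexane with a catalytic amine). The excited ester can take a hydrogen only from C17, the one γ-carbon cis to the carbonyl, through a [1,5]-shift, and the dienol so formed ketonises at C9 to 18. No new compound lies on this path.

**Step 13.** The basic ylide may enolise aldehyde 20 instead of adding to it, which epimerises C9 or draws the 8(17)-alkene into conjugation. Fallback, from 19 back to 21, avoiding the aldehyde: Mitsunobu reaction of 19 with 1-phenyl-1H-tetrazole-5-thiol (PPh3, DIAD, THF) should give the C11 sulfide 5-{[(4R,5S,9R,10R)-19-(tert-butyldiphenylsilyloxy)-12,13,14,15,16-pentanor-ent-labd-8(17)-en-11-yl]sulfanyl}-1-phenyl-1H-tetrazole F3. Oxidation at sulfur (H2O2, (NH4)6Mo7O24·4H2O, EtOH) gives the corresponding sulfone, 5-{[(4R,5S,9R,10R)-19-(tert-butyldiphenylsilyloxy)-12,13,14,15,16-pentanor-ent-labd-8(17)-en-11-yl]sulfonyl}-1-phenyl-1H-tetrazole F4. Julia–Kocienski olefination (KN(SiMe3)2, THF, −78 °C, then monomeric formaldehyde) gives 21. The carbanion sits on C11, so C9–H never becomes acidic.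

**Step 18.** The alkylborane is β-branched and next to a quaternary carbon, so transmetallation to palladium may be slow. Protodeboronation or reduction of the vinyl iodide could then win, and the free hydroxyls consume borane. Fallback, from 22 back to 28: hydroboration and mild oxidation of 22 (9-BBN, THF; then NaBO3·4H2O) gives (4R,5S,9R,10S)-13,14,15,16-tetranor-ent-labd-8(17)-ene-12,19-diol F5. Iodination of the unhindered C12 hydroxyl (I2, PPh3, imidazole, CH2Cl2, 0 °C; the neopentyl C19 hydroxyl does not undergo displacement) gives (4R,5S,9R,10S)-12-iodo-13,14,15,16-tetranor-ent-labd-8(17)-en-19-ol F6. Nickel-catalysed reductive cross-electrophile coupling of this primary iodide with vinyl iodide 26 (NiCl2(dme), 4,4'-di-tert-butyl-2,2'-bipyridine, Mn powder, DMA, rt) tolerates free hydroxyls, retains the alkene geometry and gives 28.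

## Further compounds

F1 | step 8 | (4R,10R)-19-(tert-butyldiphenylsilyloxy)-12,13,14,15,16-pentanor-ent-labda-5,8-dien-11-al | CC1=C(C=O)[C@]2(C)CCC[C@@](C)(CO[Si](c3ccccc3)(c3ccccc3)C(C)(C)C)C2=CC1
F2 | step 8 | (4R,10R)-19-(tert-butyldiphenylsilyloxy)-12,13,14,15,16-pentanor-ent-labda-5,8-dien-11-oic acid | CC1=C(C(=O)O)[C@]2(C)CCC[C@@](C)(CO[Si](c3ccccc3)(c3ccccc3)C(C)(C)C)C2=CC1
F0 | step 10 | none | none
F3 | step 13 | 5-{[(4R,5S,9R,10R)-19-(tert-butyldiphenylsilyloxy)-12,13,14,15,16-pentanor-ent-labd-8(17)-en-11-yl]sulfanyl}-1-phenyl-1H-tetrazole | C=C1CC[C@@H]2[C@](C)(CO[Si](c3ccccc3)(c3ccccc3)C(C)(C)C)CCC[C@@]2(C)[C@@H]1CSc1nnnn1-c1ccccc1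
F4 | step 13 | 5-{[(4R,5S,9R,10R)-19-(tert-butyldiphenylsilyloxy)-12,13,14,15,16-pentanor-ent-labd-8(17)-en-11-yl]sulfonyl}-1-phenyl-1H-tetrazole | C=C1CC[C@@H]2[C@](C)(CO[Si](c3ccccc3)(c3ccccc3)C(C)(C)C)CCC[C@@]2(C)[C@@H]1CS(=O)(=O)c1nnnn1-c1ccccc1
F5 | step 18 | (4R,5S,9R,10S)-13,14,15,16-tetranor-ent-labd-8(17)-ene-12,19-diol | C=C1CC[C@@H]2[C@](C)(CO)CCC[C@@]2(C)[C@@H]1CCO
F6 | step 18 | (4R,5S,9R,10S)-12-iodo-13,14,15,16-tetranor-ent-labd-8(17)-en-19-ol | C=C1CC[C@@H]2[C@](C)(CO)CCC[C@@]2(C)[C@@H]1CCI
A1 | alternative 1 | 3,4-methano trans-decalin 9-ethylene ketal with the axial C19 hydroxymethyl on C4 | OC[C@]12C[C@H]1CC[C@@]3(C)C4(OCCO4)CCC[C@H]23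
A2 | alternative 2 | trans-fused octalin C11 aldehyde with C4 gem-dimethyl ester and C8 silyloxymethyl | CC(C)(C)[Si](C)(C)OC[C@@H]1C=C[C@@H]2C(C(=O)OC)(C(=O)OC)CCC[C@@]2(C)[C@@H]1C=O
A3 | alternative 3 | 8-oxo trans-decalin with the ketal- and PMB-protected chain on C9 and C19 silyl ether | O=C1CC[C@@H]2[C@](C)(CO[Si](C)(C)C(C)(C)C)CCC[C@@]2(C)[C@@H]1CCC1(COCc2ccc(OC)cc2)OCCO1
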